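# Propolis-benzofuran A: synthesis plan built on an aldehyde/aminosiloxy-diene hetero-Diels–Alder reaction

## The problem

Propolis-benzofuran A (21) is a 3,4-dihydro-2H-pyran (ring B: O1, C2–C6) with a guaiacyl ring (ring A) on C2, an acetoxymethyl group on C3 and, on C5, a 6-acetyl-5-hydroxybenzofuran (rings C and D) attached through its C2'. The ring systems are joined only by two single bonds (C2–aryl and C5–C2'), so the task is to build ring B between two aromatic units, not to fuse rings. There are two stereocentres, C2 (R) and C3 (S), trans on neighbouring ring atoms. C2 must be set absolutely, whereas C3 can be slaved to it: while C3 lies α to a carbonyl group, equilibration should place its substituent trans to the C2 aryl group. The molecule is fragile in several places: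
- the O1–C6=C5 enol ether is hydrolysed by acid;
- the C2–O1 bond is a para-oxygenated benzylic ether that can ionise under acid, or through a quinone methide from the free phenoxide, and either path would scramble C2;
- the primary acetate has to be told apart from two phenols;
- the ortho-hydroxyacetophenone has an enolisable, reducible methyl ketone on an oxidisable hydroquinone-type ring.

The enabling feature is the oxygen pattern of ring B. C2 carries O1 and the aryl group and is therefore the carbonyl carbon of vanillin (1). C6–C5–C4–C3 is a four-carbon unit whose C5=C6 enol ether is what is left of a vinylogous ester once C4 bears oxygen. Ring B is thus the retron of a hetero-Diels–Alder reaction between an aromatic aldehyde and a 1-amino-3-siloxy diene, which forms C2–C3 and O1–C6 together and leaves C3 α to a ketone.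

## Retrosynthesis

**Acetate last (21 ⇒ 20).** The ester C–O bond of the primary acetate is cut first. An acetate would not survive the hydride, fluoride and amidine-base steps that precede it, and a β-acetoxy ketone would eliminate during the equilibration of C3. Triol 20 is simpler by one functional-group distinction. The forward step must acylate the primary aliphatic hydroxyl in the presence of two phenols, a selectivity that a lipase with an enol ester offers without protecting groups.

**One kind of protecting group (20 ⇒ 19).** All four O–Si bonds are cut together. In 19 the two phenols and the primary alcohol are tert-butyldimethylsilyl ethers and the acetyl group is its silyl enol ether. This choice keeps the phenoxide (and the quinone-methide pathway at C2) switched off until the penultimate step. It also lets a single buffered fluoride treatment return three hydroxyls and the methyl ketone. The forward step must be buffered so that no free phenoxide persists.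

**Oxygen at C4 (19 ⇒ 18 ⇒ 17 ⇒ 16).** The C4–H bond is traded for a C4–O bond, back to ketone 16. This is the one deliberate detour. The carbonyl at C4 turns O1–C6=C5–C4=O into a vinylogous ester, which fixes the position of the enol ether, acidifies C3–H for stereocontrol and exposes the cycloaddition retron. Three redox steps pay for it: reduction to 17, carbonate 18, hydrogenolysis to 19. The forward sequence must deliver hydride to C4 and not to C6, and must avoid Lewis and protic acids because of the C2 benzylic ether and the silyl enol ether. A palladium/formate hydrogenolysis under basic buffer meets the second demand and is chosen over silane/Lewis-acid reduction for that reason.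

**Key disconnection (16 ⇒ 2 + 13).** C2–C3 and O1–C6 are cut in one retro-[4+2] step, through aminal 14 and the cis ketone 15. The partners are silylated vanillin 2 and the 1-dimethylamino-3-siloxy diene 13, which already carries the benzofuran on its C2 and the silyloxymethyl group on its C4. Against a stepwise aldol/cyclisation this cut has two advantages: the electron-rich diene reacts with a merely hydrogen-bonded aldehyde, and a chiral diol can then set C2. Ring B, both stereocentres and the C5 aryl bond pattern arrive from two achiral pieces. The forward reaction must fix the aldehyde face by catalyst control, and the C3 configuration by base equilibration after the amine has been expelled.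

**Diene from a ketone (13 ⇒ 12 ⇒ 11).** The two enol O–Si bonds and the C5–C6 bond are cut. C6 and its nitrogen come from a formamide acetal condensing at the doubly activated methylene of benzofuranylmethyl ketone 11. Double enolisation of enaminone 12 then silylates the cross-conjugated enolate and, unavoidably, the aryl methyl ketone. That second silylation is used as the protection of the acetyl group. The forward steps ask for condensation at the benzylic methylene in preference to the acetyl methyl, and enolisation of a β-silyloxy ketone without elimination.

**Benzofuran early (11 ⇒ 10 ⇒ 9 ⇒ 7 + 5).** The aryl–C3' bond and the O1'–C2' bond of the furan are cut, giving bromophenol 7 and alkynol 5; alkynylphenol 8 is the intermediate. Building the benzofuran at the start, on robust compounds, is preferred to a late cross-coupling onto C5 of the sensitive pyran. The carbinol of 9 is the latent ketone. The chelated phenol is silylated (10) before oxidation to 11.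

**Starting materials (7 ⇒ 6; 5 ⇒ 3 + 4; 2 ⇒ 1).** Bromophenol 7 comes from C-acetylation of bromohydroquinone 6 para to bromine. Alkynol 5 comes from zinc-mediated propargylation of aldehyde 3 with propargyl bromide 4. Aldehyde 2 comes from silylation of vanillin 1.

## Roads not taken

**Alternative 1:** benzofuran closed last by an intramolecular Wittig reaction. The cut removes O1'–C2' and C2'=C3' of the furan, leaving the pyran-5-carbonyl chloride A1 and the ortho-hydroxybenzylphosphonium salt A2. In the forward step A1 would acylate the phenol next to the phosphoniomethyl group of A2, and triethylamine would generate the ylide, which olefinates the new ester carbonyl to give A3, one desilylation from 21.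
- Merits: C4 is never oxygenated, the acetate is already in place, the acetyl group needs no mask, and the endgame is a single step. In end-game economy this road beats the chosen plan.
- Weak points: the ester to be olefinated is a vinylogous carbonate (O1–C6=C5–C=O), doubly deactivated towards a ylide that is itself stabilised by the para acetyl group. C-acylation of the ylide and attack on the acetyl group of a second molecule are open side paths. Above all, A1 contains the whole stereochemical problem (trans C2/C3 on a dihydropyran with the correct enol ether), for which this road offers no solution.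
- Comparison: the chosen plan sets against the shorter endgame a catalytic, ring-forming step that creates both stereocentres from achiral components.

**Alternative 2:** one-carbon insertion into a dihydrofuran. C5 and its benzofuranyl group are excised (cuts at C4–C5 and C5–C6), leaving the trans-2,3-disubstituted 2,3-dihydrofuran A5 and the chlorodiazirine A4. The arylchlorocarbene from A4 would cyclopropanate the enol ether of A5. The adduct would open with loss of chloride to an oxygen-substituted allyl cation, and triethylsilane would reduce it to A6.
- Merits: on paper this is the shortest road. If it worked as drawn it would save several steps over the chosen plan, and C4 would arrive at the right oxidation level.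
- Weak points: the cation is the same alkoxy-allyl cation as in Ferrier chemistry, where hydride normally adds at the oxygen-bearing carbon (C6). That would give the 3,6-dihydro isomer. Proton loss from C3 to a 2H-pyran would destroy a stereocentre. A4 must be made by hypohalite oxidation of an amidine on an electron-rich benzofuran. The ketal in A6 can only be removed with aqueous acid, next to the enol ether and the benzylic C2–O1 bond. The ring expansion with reductive interception has no close model on dihydrofurans.
- Comparison: the chosen plan faces the same regiochemical question (hydride at C4 or C6), but under metal control and in a reaction of known type, and its ring-forming step belongs to an established class.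

**Alternative 3:** photocatalytic dehydrogenative oxy-cyclisation. Only O1–C6 is cut, giving the acyclic hydroxy alkene A7. Under blue light with 9-mesityl-10-methylacridinium tetrafluoroborate and Co(dmgH)2(py)Cl, the C2 hydroxyl would add to the terminal carbon of the vinylbenzofuran radical cation (anti-Markovnikov, 6-endo), and loss of hydrogen would give enol ether A8.
- Merits: no deoxygenation detour, the acetate is carried through, the conditions are mild, and the stereocentres are not touched in the ring closure. In redox economy it is at least equal to the chosen plan.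
- Weak points: the excited acridinium can oxidise all three electron-rich aromatic units, which is why the guaiacol oxygen must be an acetate. The radical cation of a benzylic carbinol can fragment at the C2–C3 bond. The C5 radical can lose hydrogen from C4 as well as from C6. The aryl acetate must later be cleaved beside the alkyl acetate. A7 needs its own stereoselective synthesis, most plausibly an auxiliary-controlled aldol reaction, so absolute control would be stoichiometric.
- Comparison: the chosen plan accepts three redox steps in exchange for catalytic absolute control and a ring closure whose reaction class is documented for aldehydes of this kind.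

Key step: step 9

## Assumptions

- Remark: 3-(tert-butyldimethylsilyloxy)propanal (3) is taken as a purchased compound.
- Remark: the (4S,5S) enantiomer of the diol catalyst is specified on the expectation that the hydrogen-bonded aldehyde is attacked on its Re face; should the substituted diene reverse the sense, the (4R,5R) diol is used unchanged otherwise.

## Route

Step 1
Reactants: 1 vanillin (4-hydroxy-3-methoxybenzaldehyde)
Product: 2 4-(tert-butyldimethylsilyloxy)-3-methoxybenzaldehyde
Conditions: TBSCl, imidazole, DMF, 0 °C → rt
Reagents that add atoms: tert-butyldimethylsilyl chloride, CC(C)(C)[Si](C)(C)Cl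
Why: Standard O-silylation of a phenol; the silyl ether removes the acidic proton that would quench the diene and is cleaved by fluoride at the end.

Step 2
Reactants: 3 3-(tert-butyldimethylsilyloxy)propanal; 4 propargyl bromide
Product: 5 rac-1-(tert-butyldimethylsilyloxy)hex-5-yn-3-ol
Conditions: Zn dust, THF, 0 °C → rt; aq. NH4Cl
Reagents that add atoms: none
Why: Barbier-type propargylation; the allenylzinc bromide formed in situ adds to the aldehyde through an SE2' transition state and should give the homopropargylic alcohol. The carbinol centre is racemic and is erased in step 6.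

Step 3
Reactants: 6 bromohydroquinone (2-bromobenzene-1,4-diol)
Product: 7 1-(4-bromo-2,5-dihydroxyphenyl)ethanone
Conditions: AcOH, BF3·OEt2, 100 °C; then H2O
Reagents that add atoms: acetic acid, CC(=O)O
Why: Friedel–Crafts-type C-acylation of a hydroquinone (O-acylation and Fries shift under BF3); the position ortho to a hydroxyl and para to bromine is the least hindered activated site, and the product is held as a boron chelate until work-up.

Step 4
Reactants: 7 1-(4-bromo-2,5-dihydroxyphenyl)ethanone; 5 rac-1-(tert-butyldimethylsilyloxy)hex-5-yn-3-ol
Product: 9 1-{2-[4-(tert-butyldimethylsilyloxy)-2-hydroxybutyl]-5-hydroxybenzofuran-6-yl}ethanone, via alkynylphenol 8 (not isolated)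
Conditions: PdCl2(PPh3)2 (5 mol%), CuI (10 mol%), Et3N, DMF (degassed), 80 °C
Reagents that add atoms: none
Why: Sonogashira coupling followed in the same flask by metal-assisted 5-endo-dig addition of the ortho phenoxide to the alkyne, the usual one-pot route from ortho-halophenols to 2-substituted benzofurans. The acetyl group para to bromine assists oxidative addition, and the chelated phenol and the carbinol are spectators.

Step 5
Reactants: 9 1-{2-[4-(tert-butyldimethylsilyloxy)-2-hydroxybutyl]-5-hydroxybenzofuran-6-yl}ethanone
Product: 10 1-{5-(tert-butyldimethylsilyloxy)-2-[4-(tert-butyldimethylsilyloxy)-2-hydroxybutyl]benzofuran-6-yl}ethanone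
Conditions: TBSCl (1.1 equiv), Et3N, CH2Cl2, 0 °C → rt
Reagents that add atoms: tert-butyldimethylsilyl chloride, CC(C)(C)[Si](C)(C)Cl
Why: Chemoselective O-silylation; the phenol reacts as its ammonium phenoxide, whereas a secondary alcohol is inert to the silyl chloride without a nucleophilic catalyst. The phenol is thereby protected from the oxidant of step 6.

Step 6
Reactants: 10 1-{5-(tert-butyldimethylsilyloxy)-2-[4-(tert-butyldimethylsilyloxy)-2-hydroxybutyl]benzofuran-6-yl}ethanone
Product: 11 1-[6-acetyl-5-(tert-butyldimethylsilyloxy)benzofuran-2-yl]-4-(tert-butyldimethylsilyloxy)butan-2-one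
Conditions: Dess–Martin periodinane, NaHCO3, CH2Cl2, 0 °C → rt
Reagents that add atoms: none
Why: Dess–Martin oxidation of a secondary alcohol under buffered, non-basic conditions, so that the β-silyloxy ketone does not eliminate and the silyl ethers stay intact.

Step 7
Reactants: 11 1-[6-acetyl-5-(tert-butyldimethylsilyloxy)benzofuran-2-yl]-4-(tert-butyldimethylsilyloxy)butan-2-one
Product: 12 (E)-2-[6-acetyl-5-(tert-butyldimethylsilyloxy)benzofuran-2-yl]-5-(tert-butyldimethylsilyloxy)-1-(dimethylamino)pent-1-en-3-one
Conditions: Me2NCH(OMe)2 (2 equiv), toluene, 55 °C
Reagents that add atoms: N,N-dimethylformamide dimethyl acetal, COC(OC)N(C)C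
Why: Aminomethylenation (enaminone formation) at the methylene flanked by the ketone and the benzofuran, which is far more acidic than the other α-methylene or the aryl methyl ketone. Keeping the temperature moderate should leave the acetyl group untouched.

Step 8
Reactants: 12 (E)-2-[6-acetyl-5-(tert-butyldimethylsilyloxy)benzofuran-2-yl]-5-(tert-butyldimethylsilyloxy)-1-(dimethylamino)pent-1-en-3-one
Product: 13 (1E,3Z)-1-(dimethylamino)-3,5-bis(tert-butyldimethylsilyloxy)-2-{5-(tert-butyldimethylsilyloxy)-6-[1-(tert-butyldimethylsilyloxy)vinyl]benzofuran-2-yl}penta-1,3-diene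
Conditions: KN(SiMe3)2 (2.4 equiv), THF, −78 °C; then TBSCl, −78 °C → rt; non-aqueous work-up, used crude
Reagents that add atoms: tert-butyldimethylsilyl chloride, CC(C)(C)[Si](C)(C)Cl
Why: Double kinetic enolisation and O-silylation, the standard preparation of 1-amino-3-siloxy dienes from vinylogous amides; the Z enolate places the silyloxymethyl group on the outside of the diene. The aryl methyl ketone is silylated in the same operation and travels as its enol ether. At −78 °C the β-silyloxy enolate should be silylated before it can eliminate.

Step 9
Reactants: 2 4-(tert-butyldimethylsilyloxy)-3-methoxybenzaldehyde; 13 (1E,3Z)-1-(dimethylamino)-3,5-bis(tert-butyldimethylsilyloxy)-2-{5-(tert-butyldimethylsilyloxy)-6-[1-(tert-butyldimethylsilyloxy)vinyl]benzofuran-2-yl}penta-1,3-diene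
Product: 16 (2R,3S)-2-[4-(tert-butyldimethylsilyloxy)-3-methoxyphenyl]-3-(tert-butyldimethylsilyloxymethyl)-5-{5-(tert-butyldimethylsilyloxy)-6-[1-(tert-butyldimethylsilyloxy)vinyl]benzofuran-2-yl}-2,3-dihydro-4H-pyran-4-one, via endo cycloadduct 14 (not isolated), via cis-dihydropyranone 15 (not isolated)
Conditions: (4S,5S)-2,2-dimethyl-α,α,α',α'-tetra(1-naphthyl)-1,3-dioxolane-4,5-dimethanol (20 mol%), toluene, −40 °C; then AcCl, CH2Cl2, −78 °C, aq. NaHCO3; then DBU (0.2 equiv), CH2Cl2, 0 °C
Reagents that add atoms: none
Why: One hydroxyl of the diol hydrogen-bonds to the formyl oxygen of 2, and diene 13 adds in a concerted, asynchronous normal-demand hetero-Diels–Alder reaction; its silyloxymethyl-bearing terminus bonds to the formyl carbon (C2–C3) and its amino-bearing terminus to oxygen (O1–C6), giving aminal 14. Acetyl chloride then acylates the aminal nitrogen, the acylammonium group leaves with help from O1, and chloride removes the C4 silyl group to give the vinylogous ester. The closest known reaction type is the hydrogen-bond-catalysed enantioselective hetero-Diels–Alder reaction of 1-amino-3-siloxy-1,3-dienes with aldehydes to 2-substituted 2,3-dihydro-4H-pyran-4-ones, applied here to a diene substituted at C2 and C4. Ring B is closed by an intermolecular [4+2] cycloaddition, both ring bonds forming in one suprafacial event. C2 is set by the catalyst, which shields one face so that the diene adds to the Re face of the aldehyde (2R); endo and exo approaches use the same aldehyde face and therefore converge on 2R. C3 is first set kinetically (endo, cis, 15) and is then equilibrated by DBU through the C3 enolate to the trans isomer 16, in which both substituents are pseudo-equatorial on the half-chair. Regiochemistry follows from the push of the amino and siloxy groups, and the aryl silyl enol ether does not compete because it is not nucleophilic enough for an aldehyde that is only hydrogen-bonded. The step needs the catalysed path to outrun the unselective background reaction, hence the low temperature and non-polar solvent, and it needs the base step to stop at epimerisation, hence catalytic DBU at 0 °C.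

Step 10
Reactants: 16 (2R,3S)-dihydropyranone from step 9
Product: 17 (2R)-2,3-trans-2-[4-(tert-butyldimethylsilyloxy)-3-methoxyphenyl]-3-(tert-butyldimethylsilyloxymethyl)-5-{5-(tert-butyldimethylsilyloxy)-6-[1-(tert-butyldimethylsilyloxy)vinyl]benzofuran-2-yl}-3,4-dihydro-2H-pyran-4-ol (both C4 epimers, used crude)
Conditions: i-Bu2AlH, CH2Cl2, −78 °C; Rochelle salt, pH ≥ 7
Reagents that add atoms: none
Why: 1,2-Reduction of a vinylogous ester by an aluminium hydride, acid-free so that the silyl enol ether and the ionisable allylic alcohol survive. The C4 configuration (expected mainly trans to C3 by axial attack) is immaterial because C4 becomes a methylene group in step 12.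

Step 11
Reactants: 17 allylic alcohol from step 10
Product: 18 methyl carbonate of 17 at the C4 oxygen (2R, 2,3-trans, both C4 epimers)
Conditions: ClCO2Me, pyridine, DMAP (cat.), CH2Cl2, 0 °C
Reagents that add atoms: methyl chloroformate, COC(Cl)=O
Why: Acylation of a secondary allylic alcohol to a carbonate under basic conditions. Should the carbonate shift to C6 by allylic transposition, both isomers would feed the same allylpalladium intermediate in step 12.

Step 12
Reactants: 18 methyl carbonate from step 11
Product: 19 (2R,3S)-2-[4-(tert-butyldimethylsilyloxy)-3-methoxyphenyl]-3-(tert-butyldimethylsilyloxymethyl)-5-{5-(tert-butyldimethylsilyloxy)-6-[1-(tert-butyldimethylsilyloxy)vinyl]benzofuran-2-yl}-3,4-dihydro-2H-pyran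
Conditions: Pd2(dba)3·CHCl3 (2.5 mol%), n-Bu3P (10 mol%), HCO2H, Et3N (excess), THF, 25–40 °C
Reagents that add atoms: none
Why: Tsuji–Trost-type ionisation by zerovalent palladium followed by formate hydrogenolysis: the formate bound to palladium loses CO2 and hydride is transferred within the allyl complex. With a trialkylphosphine, palladium should sit on the less hindered, oxygen-bearing terminus C6 and hydride should go to the more hindered terminus C4, leaving the C5=C6 enol ether conjugated with the benzofuran. No stereocentre is formed or touched, and the amine buffer protects the acid-labile groups.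

Step 13
Reactants: 19 tetrasilylated dihydropyran from step 12
Product: 20 1-{5-hydroxy-2-[(2R,3S)-2-(4-hydroxy-3-methoxyphenyl)-3-(hydroxymethyl)-3,4-dihydro-2H-pyran-5-yl]benzofuran-6-yl}ethanone
Conditions: Bu4NF, AcOH (1:1), THF, 0 °C → rt
Reagents that add atoms: none
Why: Fluoride desilylation of two aryl ethers, one primary alkyl ether and the enol ether, the last returning the methyl ketone on protonation. Acetic acid keeps the phenols protonated, so that neither quinone-methide opening of the C2–O1 bond nor air oxidation of the hydroquinone-type ring can start.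

Step 14
Reactants: 20 triol from step 13
Product: 21 propolis-benzofuran A, [(2R,3S)-5-(6-acetyl-5-hydroxybenzofuran-2-yl)-2-(4-hydroxy-3-methoxyphenyl)-3,4-dihydro-2H-pyran-3-yl]methyl acetate
Conditions: immobilised Candida antarctica lipase B, vinyl acetate, THF, 35 °C
Reagents that add atoms: vinyl acetate, C=COC(C)=O
Why: Lipase-catalysed transesterification with an enol ester; lipases acylate primary aliphatic alcohols and leave phenols alone. The reaction is irreversible because the leaving enol tautomerises, and the neutral medium spares the enol ether and the benzylic ether.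

## Compound list

1 | vanillin | COc1cc(C=O)ccc1O | starting material
2 | 4-(tert-butyldimethylsilyloxy)-3-methoxybenzaldehyde | COc1cc(C=O)ccc1O[Si](C)(C)C(C)(C)C | intermediate
3 | 3-(tert-butyldimethylsilyloxy)propanal | O=CCCO[Si](C)(C)C(C)(C)C | starting material
4 | propargyl bromide | BrCC#C | starting material
5 | rac-1-(tert-butyldimethylsilyloxy)hex-5-yn-3-ol | C#CCC(O)CCO[Si](C)(C)C(C)(C)C | intermediate
6 | bromohydroquinone | Oc1ccc(O)c(Br)c1 | starting material
7 | 1-(4-bromo-2,5-dihydroxyphenyl)ethanone | CC(=O)c1cc(O)c(Br)cc1O | intermediate
8 | 1-{4-[6-(tert-butyldimethylsilyloxy)-4-hydroxyhex-1-yn-1-yl]-2,5-dihydroxyphenyl}ethanone (not isolated) | CC(=O)c1cc(O)c(C#CCC(O)CCO[Si](C)(C)C(C)(C)C)cc1O | intermediate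
9 | 1-{2-[4-(tert-butyldimethylsilyloxy)-2-hydroxybutyl]-5-hydroxybenzofuran-6-yl}ethanone | CC(=O)c1cc2oc(CC(O)CCO[Si](C)(C)C(C)(C)C)cc2cc1O | intermediate
10 | 1-{5-(tert-butyldimethylsilyloxy)-2-[4-(tert-butyldimethylsilyloxy)-2-hydroxybutyl]benzofuran-6-yl}ethanone | CC(=O)c1cc2oc(CC(O)CCO[Si](C)(C)C(C)(C)C)cc2cc1O[Si](C)(C)C(C)(C)C | intermediate
11 | 1-[6-acetyl-5-(tert-butyldimethylsilyloxy)benzofuran-2-yl]-4-(tert-butyldimethylsilyloxy)butan-2-one | CC(=O)c1cc2oc(CC(=O)CCO[Si](C)(C)C(C)(C)C)cc2cc1O[Si](C)(C)C(C)(C)C | intermediate
12 | (E)-2-[6-acetyl-5-(tert-butyldimethylsilyloxy)benzofuran-2-yl]-5-(tert-butyldimethylsilyloxy)-1-(dimethylamino)pent-1-en-3-one | CN(C)/C=C(\c1cc2cc(O[Si](C)(C)C(C)(C)C)c(C(C)=O)cc2o1)C(=O)CCO[Si](C)(C)C(C)(C)C | intermediate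
13 | (1E,3Z)-1-(dimethylamino)-3,5-bis(tert-butyldimethylsilyloxy)-2-{5-(tert-butyldimethylsilyloxy)-6-[1-(tert-butyldimethylsilyloxy)vinyl]benzofuran-2-yl}penta-1,3-diene | CN(C)/C=C(\c1cc2cc(O[Si](C)(C)C(C)(C)C)c(C(=C)O[Si](C)(C)C(C)(C)C)cc2o1)/C(O[Si](C)(C)C(C)(C)C)=C/CO[Si](C)(C)C(C)(C)C | intermediate
14 | (2R,3R,6S)-6-(dimethylamino)-4-(tert-butyldimethylsilyloxy)-3,6-dihydro-2H-pyran cycloadduct with the C2 aryl, C3 silyloxymethyl and C5 benzofuranyl groups of 16, drawn as the all-cis endo adduct (not isolated) | COc1cc([C@@H]2O[C@H](N(C)C)C(c3cc4cc(O[Si](C)(C)C(C)(C)C)c(C(=C)O[Si](C)(C)C(C)(C)C)cc4o3)=C(O[Si](C)(C)C(C)(C)C)[C@@H]2CO[Si](C)(C)C(C)(C)C)ccc1O[Si](C)(C)C(C)(C)C | intermediate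
15 | (2R,3R)-cis epimer of 16 (not isolated) | COc1cc([C@@H]2OC=C(c3cc4cc(O[Si](C)(C)C(C)(C)C)c(C(=C)O[Si](C)(C)C(C)(C)C)cc4o3)C(=O)[C@@H]2CO[Si](C)(C)C(C)(C)C)ccc1O[Si](C)(C)C(C)(C)C | intermediate
16 | (2R,3S)-2-[4-(tert-butyldimethylsilyloxy)-3-methoxyphenyl]-3-(tert-butyldimethylsilyloxymethyl)-5-{5-(tert-butyldimethylsilyloxy)-6-[1-(tert-butyldimethylsilyloxy)vinyl]benzofuran-2-yl}-2,3-dihydro-4H-pyran-4-one | COc1cc([C@@H]2OC=C(c3cc4cc(O[Si](C)(C)C(C)(C)C)c(C(=C)O[Si](C)(C)C(C)(C)C)cc4o3)C(=O)[C@H]2CO[Si](C)(C)C(C)(C)C)ccc1O[Si](C)(C)C(C)(C)C | intermediate
17 | C4 alcohol of 16 (2R, 2,3-trans; C4 epimer mixture, configuration at C4 not defined) | COc1cc([C@@H]2OC=C(c3cc4cc(O[Si](C)(C)C(C)(C)C)c(C(=C)O[Si](C)(C)C(C)(C)C)cc4o3)C(O)[C@H]2CO[Si](C)(C)C(C)(C)C)ccc1O[Si](C)(C)C(C)(C)C | intermediate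
18 | C4 methyl carbonate of 17 (2R, 2,3-trans; C4 epimer mixture) | COc1cc([C@@H]2OC=C(c3cc4cc(O[Si](C)(C)C(C)(C)C)c(C(=C)O[Si](C)(C)C(C)(C)C)cc4o3)C(OC(=O)OC)[C@H]2CO[Si](C)(C)C(C)(C)C)ccc1O[Si](C)(C)C(C)(C)C | intermediate
19 | (2R,3S)-2-[4-(tert-butyldimethylsilyloxy)-3-methoxyphenyl]-3-(tert-butyldimethylsilyloxymethyl)-5-{5-(tert-butyldimethylsilyloxy)-6-[1-(tert-butyldimethylsilyloxy)vinyl]benzofuran-2-yl}-3,4-dihydro-2H-pyran | COc1cc([C@@H]2OC=C(c3cc4cc(O[Si](C)(C)C(C)(C)C)c(C(=C)O[Si](C)(C)C(C)(C)C)cc4o3)C[C@H]2CO[Si](C)(C)C(C)(C)C)ccc1O[Si](C)(C)C(C)(C)C | intermediate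
20 | 1-{5-hydroxy-2-[(2R,3S)-2-(4-hydroxy-3-methoxyphenyl)-3-(hydroxymethyl)-3,4-dihydro-2H-pyran-5-yl]benzofuran-6-yl}ethanone | COc1cc([C@@H]2OC=C(c3cc4cc(O)c(C(C)=O)cc4o3)C[C@H]2CO)ccc1O | intermediate
21 | propolis-benzofuran A | COc1cc([C@@H]2OC=C(c3cc4cc(O)c(C(C)=O)cc4o3)C[C@H]2COC(C)=O)ccc1O | target

## Step count and risk

Total: 14 steps. Longest linear sequence: 12 steps (6 → 7 → 9 → 10 → 11 → 12 → 13 → 16 → 17 → 18 → 19 → 20 → 21).

**Step 9 (key step).**
- What may go wrong: the diene is substituted at both C2 and C4 and the aldehyde is electron-rich, so the catalysed cycloaddition may be slow. The uncatalysed background reaction, which has no facial preference, and hydrolysis of the diene could then compete, giving poor facial selectivity at C2. In the base step, β-elimination across C3–C2 (ring opening and reclosure) would erode C2, and loss of silyloxide from the C3 enolate would destroy the side chain.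
- Fallback: change the mode of activation from hydrogen bonding to coordination of the aldehyde by a chiral Lewis acid. A chromium salen chloride, (salen)CrCl with salen = N,N'-bis(3,5-di-tert-butylsalicylidene)cyclohexane-1,2-diaminate, is of a type known to accept amino-siloxy dienes. It would be used at higher temperature, followed by the same acetyl chloride treatment, and the equilibration would be run with triethylamine in place of DBU. The fallback sets out from 2 and 13 and returns at 16; it makes no new compound.

**Step 12.**
- What may go wrong: hydride transfer to C6 instead of C4 within the allylpalladium intermediate (the oxygen-bearing terminus is the more electrophilic one), or β-hydride loss from C3 to a 2H-pyran.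
- Fallback: accept delivery at C6 and correct the alkene afterwards. Starting from 18, the same palladium/formate reduction, if it takes the other course, gives (2R,3S)-2-[4-(tert-butyldimethylsilyloxy)-3-methoxyphenyl]-3-(tert-butyldimethylsilyloxymethyl)-5-{5-(tert-butyldimethylsilyloxy)-6-[1-(tert-butyldimethylsilyloxy)vinyl]benzofuran-2-yl}-3,6-dihydro-2H-pyran F1. F1 is then isomerised with RuHCl(CO)(PPh3)3 in toluene at 80 °C: hydrometalation at the benzofuran-bearing carbon and β-hydride elimination towards C6 move the double bond into conjugation with O1. The fallback returns at 19.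

**Step 8.**
- What may go wrong: E1cB loss of the β-silyloxy group from the potassium enolate, incomplete double O-silylation, or hydrolysis of the diene on handling.
- Fallback: soft enolisation, in which both carbonyl oxygens are silylated first by TBSOTf and the resulting cations are deprotonated by Et3N (Et2O, −78 → 0 °C), so that no free enolate is ever present. The fallback sets out from 12 and returns at 13; it makes no new compound.

**Step 4.**
- What may go wrong: slow oxidative addition into an aryl bromide whose ortho oxygen is a phenoxide under the reaction conditions, so that alkyne homocoupling and oxidation of the hydroquinone take over.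
- Fallback: protect, couple, then cyclise. Starting from 7, Ac2O/pyridine gives 2-acetyl-5-bromo-1,4-phenylene diacetate F2, an electron-poorer and non-ionisable bromide. Sonogashira coupling with 5 gives 2-acetyl-5-[6-(tert-butyldimethylsilyloxy)-4-hydroxyhex-1-yn-1-yl]-1,4-phenylene diacetate F3. Methanolysis (K2CO3, MeOH, 0 °C) returns to the route at 8, which is closed to 9 with CuI/Et3N in DMF.

**Step 14.**
- What may go wrong: slow enzymatic acylation of a primary alcohol that sits next to a stereocentre and a bulky aryl-bearing carbon, so that conversion stalls or unselective chemical acylation of a phenol intervenes.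
- Fallback: chemical differentiation after exhaustive acylation. Starting from 20, Ac2O/pyridine gives the triacetate, [(2R,3S)-5-(5-acetoxy-6-acetylbenzofuran-2-yl)-2-(4-acetoxy-3-methoxyphenyl)-3,4-dihydro-2H-pyran-3-yl]methyl acetate F4. The two aryl acetates are then cleaved selectively with NH4OAc in aqueous methanol at rt, which leaves alkyl acetates intact, returning at 21.

## Further compounds

F0 | step 9 | none | none
F1 | step 12 | (2R,3S)-2-[4-(tert-butyldimethylsilyloxy)-3-methoxyphenyl]-3-(tert-butyldimethylsilyloxymethyl)-5-{5-(tert-butyldimethylsilyloxy)-6-[1-(tert-butyldimethylsilyloxy)vinyl]benzofuran-2-yl}-3,6-dihydro-2H-pyran | COc1cc([C@@H]2OCC(c3cc4cc(O[Si](C)(C)C(C)(C)C)c(C(=C)O[Si](C)(C)C(C)(C)C)cc4o3)=C[C@H]2CO[Si](C)(C)C(C)(C)C)ccc1O[Si](C)(C)C(C)(C)C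
F0 | step 8 | none | none
F2 | step 4 | 2-acetyl-5-bromo-1,4-phenylene diacetate | CC(=O)c1cc(OC(C)=O)c(Br)cc1OC(C)=O
F3 | step 4 | 2-acetyl-5-[6-(tert-butyldimethylsilyloxy)-4-hydroxyhex-1-yn-1-yl]-1,4-phenylene diacetate | CC(=O)c1cc(OC(C)=O)c(C#CCC(O)CCO[Si](C)(C)C(C)(C)C)cc1OC(C)=O
F4 | step 14 | [(2R,3S)-5-(5-acetoxy-6-acetylbenzofuran-2-yl)-2-(4-acetoxy-3-methoxyphenyl)-3,4-dihydro-2H-pyran-3-yl]methyl acetate | COc1cc([C@@H]2OC=C(c3cc4cc(OC(C)=O)c(C(C)=O)cc4o3)C[C@H]2COC(C)=O)ccc1OC(C)=O
A1 | alternative 1 | (2R,3S)-3-(acetoxymethyl)-2-[4-(tert-butyldimethylsilyloxy)-3-methoxyphenyl]-3,4-dihydro-2H-pyran-5-carbonyl chloride | COc1cc([C@@H]2OC=C(C(Cl)=O)C[C@H]2COC(C)=O)ccc1O[Si](C)(C)C(C)(C)C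
A2 | alternative 1 | (4-acetyl-2,5-dihydroxybenzyl)triphenylphosphonium bromide | CC(=O)c1cc(O)c(C[P+](c2ccccc2)(c2ccccc2)c2ccccc2)cc1O.[Br-]
A3 | alternative 1 | propolis-benzofuran A tert-butyldimethylsilyl ether at the guaiacol oxygen (2R,3S) | COc1cc([C@@H]2OC=C(c3cc4cc(O)c(C(C)=O)cc4o3)C[C@H]2COC(C)=O)ccc1O[Si](C)(C)C(C)(C)C
A4 | alternative 2 | 3-chloro-3-[5-(tert-butyldimethylsilyloxy)-6-(2-methyl-1,3-dioxolan-2-yl)benzofuran-2-yl]-3H-diazirine | ClC1(N=N1)c1cc2cc(O[Si](C)(C)C(C)(C)C)c(C3(C)OCCO3)cc2o1
A5 | alternative 2 | {(2R,3S)-2-[4-(tert-butyldimethylsilyloxy)-3-methoxyphenyl]-2,3-dihydrofuran-3-yl}methyl acetate | COc1cc([C@@H]2OC=C[C@H]2COC(C)=O)ccc1O[Si](C)(C)C(C)(C)C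
A6 | alternative 2 | (2R,3S)-bis(tert-butyldimethylsilyl) ether of propolis-benzofuran A with the acetyl group as its ethylene ketal | COc1cc([C@@H]2OC=C(c3cc4cc(O[Si](C)(C)C(C)(C)C)c(C5(C)OCCO5)cc4o3)C[C@H]2COC(C)=O)ccc1O[Si](C)(C)C(C)(C)C
A7 | alternative 3 | (2S)-2-[(R)-(4-acetoxy-3-methoxyphenyl)(hydroxy)methyl]-4-[6-acetyl-5-(tert-butyldimethylsilyloxy)benzofuran-2-yl]pent-4-en-1-yl acetate | COc1cc([C@H](O)[C@H](COC(C)=O)CC(=C)c2cc3cc(O[Si](C)(C)C(C)(C)C)c(C(C)=O)cc3o2)ccc1OC(C)=O
A8 | alternative 3 | (2R,3S)-propolis-benzofuran A with an acetate on the guaiacol oxygen and a tert-butyldimethylsilyl ether on the benzofuran oxygen | COc1cc([C@@H]2OC=C(c3cc4cc(O[Si](C)(C)C(C)(C)C)c(C(C)=O)cc4o3)C[C@H]2COC(C)=O)ccc1OC(C)=O
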